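If free substrate passes into target at a rate proportional to itself, a run can be timed by counting half-lives of that passage, and that is what I did.

| flask | substrate | reagent | temperature | remark | time |
|---|---|---|---|---|---|
| east | 0.010 M (fed, over 50 min) | 0.64 equiv | 95 °C | run made earlier |  |
| north-west | 0.010 M (fed, over 50 min) | 1.4 equiv | 110 °C | run made earlier |  |
| maple | 0.010 M (fed, over 50 min) | 0.950 equiv | 100 °C |  | 5.0 h |
| birch | 0.010 M | 0.950 equiv | 120 °C | everything together at the start | 5.0 h |

- east (time / h: target / %, substrate / %): 0.333: 0, 38.3; 0.500: 0, 57.2; 0.667: 0, 74.1; 1.00: 0.8, 87.6; 1.50: 0.8, 80.2; 2.50: 2.5, 72.6; 4.00: 6.2, 64.7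
- north-west (time / h: target / %, substrate / %): 0.333: 0.2, 33.0; 0.667: 1.3, 59.8; 1.00: 3.3, 67.0; 1.50: 7.2, 55.9; 2.00: 10.4, 47.3; 2.50: 13.1, 41.6

(each reading ± 0.5 percentage points)

- which one finishes higher in amount of target, in percent of the substrate charged ("neither" within 2 percentage points) (maple / birch / neither)
- amount of target at the end, in percent of the substrate charged, maple
- amount of target at the end, in percent of the substrate charged, birch

- percentages count the whole charge, also what has not yet gone in
- a reading of substrate is of its free form alone

1. The first rung was the feed. In north-west the substrate reading stood highest, at 67.0%, at 1.00 h, just after a feed of 50 min.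

2. The next rung was the loss of substrate. From that reading on, the readings of north-west's free substrate fell with a half-life, read over that stretch, of 2.18 h.

3. The last rung was target. I defined k, a pseudo-first-order constant, as the late rise of target per hour divided by the mean substrate over the same stretch. The target half-life τ is the time in which k by itself would halve the free substrate. North-west gave k = 0.121 /h, so τ = 5.73 h. This was longer than the loss half-life, so I took target to be one exit among others.

4. East gave k = 0.0359 /h. Both values are readings with scatter, and I ignored the difference in reagent between the runs. Taking ln k as linear in temperature, I got τ = 12.9 h for maple and τ = 2.55 h for birch, the target half-life. Maple's feed was short against its τ.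

5. Dividing the time by τ gave a count n of 0.389 half-lives for maple and 1.96 for birch. With target as sole exit, these counts would pass on 23.6% and 74.3%, which I call the marks. I expected birch ahead, with both flasks under their marks.

The forecast also said birch, with 17% for maple and 35% for birch, trimmed for “a side loss that is worse when hot”. The flasks gave birch, with 13.0% for maple and 50.5% for birch.

    substrate + reagent ⇌ intermediate A (K = 25.0 /M, k = 36.8 /M/h, Ea = 93.0 kJ/mol, ΔH = −49.0 kJ/mol)
    substrate ⇌ intermediate B (K = 0.281, k = 0.0838 /h, Ea = 119 kJ/mol, ΔH = −21.0 kJ/mol)
    substrate + reagent → side product (k = 14.2 /M/h, Ea = 58.0 kJ/mol)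
    intermediate B → target (k = 0.614 /h, Ea = 106 kJ/mol)
    (constants at 100 °C)

Birch's count of 1.96 against maple's 0.389 went with the same order of target, and birch ended under its mark of 74.3%. Birch run at maple's temperature ended at 14.2% instead of 50.5%, so the difference in temperature was the main reason for the gap between the flasks. Birch with the substrate fed as in maple ended at 49.1%, so the way the substrate went in was not the reason.

In a neighbouring flask, maple repeated at 125 °C, τ shortened to 1.70 h, which gave 2.94 half-lives and a mark of 87.0%. That flask gave 56.4% of target, with 39.1% of side product.

The earlier runs and the new flask were generated by integration for substances that don't exist, noise included.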